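The route rests on cutting the C3–C4 bond of the oxolane ring, where C3 is the spiro carbon shared with the oxirane (it bears the oxirane O and CH2) and C4 is the ring CH carrying the 3-hydroxy-4-methoxybenzyl group. An Ireland–Claisen rearrangement of an (R,E)-allylic ester of glyceric acid acetonide forms this bond and both stereocentres in one operation. The dioxolane stands in for the oxirane, and the rearrangement leaves a carboxyl group (future C2) and a propenyl group (future C5). Alkene cleavage with lactonisation, aryllithium addition, oxocarbenium reduction (setting C2) and a final oxirane closure from the unmasked diol complete the synthesis.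

Key step: step 8

Remark on the chemistry: atoms are numbered as in the oxolane ring (O1, C2 aryl-bearing, C3 spiro, C4 benzyl-bearing, C5), and in this numbering the target is (2S,3S,4S). The dioxolane stereocentre of 9–11 is planarised in step 8, so either enantiomer of 9 would serve.

Step 1
Reactants: 1 isovanillin (3-hydroxy-4-methoxybenzaldehyde)
Product: 2 3-(benzyloxy)-4-methoxybenzaldehyde
Conditions: BnBr, K2CO3, DMF, rt
Reagents that add atoms: benzyl bromide, BrCc1ccccc1
Why: Williamson etherification of the phenoxide with a benzylic bromide (SN2) should be clean because the aldehyde is inert to K2CO3.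

Step 2
Reactants: 2 3-(benzyloxy)-4-methoxybenzaldehyde
Product: 3 [3-(benzyloxy)-4-methoxyphenyl]methanol
Conditions: NaBH4, MeOH, 0 °C
Reagents that add atoms: none
Why: Borohydride reduction of an aryl aldehyde should give the benzylic alcohol without touching either ether.

Step 3
Reactants: 3 [3-(benzyloxy)-4-methoxyphenyl]methanol
Product: 4 3-(benzyloxy)-4-methoxybenzyl bromide
Conditions: PBr3, CH2Cl2, 0 °C; used without storage
Reagents that add atoms: phosphorus tribromide, BrP(Br)Br
Why: Bromination of a benzylic alcohol through its phosphite ester (SN2 by bromide) is standard, and the electron-rich bromide is taken on fresh to avoid self-condensation.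

Step 4
Reactants: 4 3-(benzyloxy)-4-methoxybenzyl bromide; 5 (R)-but-3-yn-2-ol
Product: 7 (R)-5-[3-(benzyloxy)-4-methoxyphenyl]pent-3-yn-2-ol, via magnesium alkynide 6 (not isolated)
Conditions: 5, EtMgBr (2.1 equiv), THF, 0 °C → rt; CuCl (10 mol %), then 4, THF, rt → 50 °C; aq. NH4Cl
Reagents that add atoms: none
Why: Copper-catalysed sp–sp3 coupling of an alkynylmagnesium bromide with a benzylic bromide should join the fragments, with the carbinol masked in the flask as its magnesium alkoxide and its (R) centre untouched.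

Step 5
Reactants: 7 (R)-5-[3-(benzyloxy)-4-methoxyphenyl]pent-3-yn-2-ol
Product: 8 (2R,3E)-5-[3-(benzyloxy)-4-methoxyphenyl]pent-3-en-2-ol
Conditions: NaAlH2(OCH2CH2OMe)2 (Red-Al), THF, 0 °C → rt; aq. potassium sodium tartrate
Reagents that add atoms: none
Why: trans-Hydroalumination of the propargylic alkoxide by internal hydride delivery, followed by protonolysis, should give only the E allylic alcohol and leaves the carbinol centre alone.

Step 6
Reactants: 9 methyl (S)-2,2-dimethyl-1,3-dioxolane-4-carboxylate
Product: 10 (S)-2,2-dimethyl-1,3-dioxolane-4-carboxylic acid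
Conditions: LiOH·H2O, THF/H2O, 0 °C; cold 1 M HCl to pH 3, EtOAc extraction; used crude at once
Reagents that add atoms: lithium hydroxide, [Li+].[OH-]
Why: Ester saponification (acyl substitution by hydroxide) with cold, brief acidification should keep the acetonide, and immediate use avoids self-catalysed acetal loss of the free acid.

Step 7
Reactants: 8 (2R,3E)-5-[3-(benzyloxy)-4-methoxyphenyl]pent-3-en-2-ol; 10 (S)-2,2-dimethyl-1,3-dioxolane-4-carboxylic acid
Product: 11 (2R,3E)-5-[3-(benzyloxy)-4-methoxyphenyl]pent-3-en-2-yl (4S)-2,2-dimethyl-1,3-dioxolane-4-carboxylate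
Conditions: DCC, DMAP (cat.), CH2Cl2, 0 °C → rt
Reagents that add atoms: none
Why: Steglich esterification acylates the secondary allylic alcohol at oxygen under neutral conditions, so the carbinol C–O bond is not broken and the (R) centre and E alkene are retained.

Step 8
Reactants: 11 (2R,3E)-5-[3-(benzyloxy)-4-methoxyphenyl]pent-3-en-2-yl (4S)-2,2-dimethyl-1,3-dioxolane-4-carboxylate
Product: 14 (4S)-4-{(2S,3E)-1-[3-(benzyloxy)-4-methoxyphenyl]pent-3-en-2-yl}-2,2-dimethyl-1,3-dioxolane-4-carboxylic acid, via silyl ketene acetal 12 (not isolated), via trimethylsilyl ester 13 (not isolated)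
Conditions: LiN(iPr)2, Me3SiCl/Et3N (present from the start), THF, −95 → −78 °C, then rt → 50 °C; aq. pH 4 buffer work-up
Reagents that add atoms: none
Why: The amide base removes the dioxolane α-hydrogen while Me3SiCl is already present, so the lithium enolate (Li bridging the enolate O and the ring O) is silylated to ketene acetal 12 before the β ring oxygen can be expelled; on warming, 12 undergoes a concerted suprafacial [3,3] shift through a chair that forms the C3–C4 bond, breaks the ester C–O bond and transposes the alkene, giving silyl ester 13, which water hydrolyses to 14. The closest known reaction type is the Ireland–Claisen rearrangement of chelated α-alkoxy esters of secondary allylic alcohols with 1,3-chirality transfer. No ring closes in this step; the dioxolane is carried through intact and ends up attached through its quaternary carbon. Both new stereocentres (quaternary C3 and tertiary C4, each S) are fixed together in the chair: the (R) carbinol, with its methyl equatorial, dictates which face of the E allyl unit bonds, and the ketene acetal geometry (Me3SiO cis to the ring O, so ring O equatorial and ring CH2 axial) dictates the face of the enolate carbon. The step needs one ketene acetal geometry and the chair over the boat; lithium chelation by the ring oxygen under kinetic enolisation secures the former, and the equatorial placement of methyl, benzylic arm and ring oxygen secures the latter. The new quaternary centre cannot epimerise, and the carbinol centre is consumed to give the E propenyl group.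

Step 9
Reactants: 14 (4S)-4-{(2S,3E)-1-[3-(benzyloxy)-4-methoxyphenyl]pent-3-en-2-yl}-2,2-dimethyl-1,3-dioxolane-4-carboxylic acid
Product: 17 (5S,9S)-9-[3-(benzyloxy)-4-methoxybenzyl]-2,2-dimethyl-1,3,7-trioxaspiro[4.4]nonan-6-one, via ozonide 15 (not isolated), via hydroxy acid 16 (not isolated)
Conditions: O3, CH2Cl2, −78 °C (Sudan red 7B end point); NaBH4, MeOH, −78 → 0 °C; cold aq. citric acid to pH 3; PPTS (cat.), CH2Cl2, rt
Reagents that add atoms: ozone, [O-][O+]=O
Why: Ozonolysis of the disubstituted alkene (far faster than attack on the alkoxyarenes when stopped at the dye end point), hydride reduction of the ozonide to the primary alcohol and lactonisation by 5-exo-trig acyl substitution, helped by the fully substituted α-carbon, should give the γ-lactone with both stereocentres untouched.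

Step 10
Reactants: 18 4-bromo-2-methoxyphenol
Product: 19 1-(benzyloxy)-4-bromo-2-methoxybenzene
Conditions: BnBr, K2CO3, DMF, rt
Reagents that add atoms: benzyl bromide, BrCc1ccccc1
Why: Williamson etherification of the phenoxide (SN2) is routine and leaves the aryl bromide intact.

Step 11
Reactants: 17 (5S,9S)-9-[3-(benzyloxy)-4-methoxybenzyl]-2,2-dimethyl-1,3,7-trioxaspiro[4.4]nonan-6-one; 19 1-(benzyloxy)-4-bromo-2-methoxybenzene
Product: 21 (3S,4S)-2-[4-(benzyloxy)-3-methoxyphenyl]-2-hydroxy lactol of 17 (anomeric centre undefined), via aryllithium 20 (not isolated)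
Conditions: 19, n-BuLi, THF, −78 °C; then 17, THF, −78 °C; aq. NH4Cl
Reagents that add atoms: none
Why: Bromine–lithium exchange followed by 1,2-addition of the aryllithium to the lactone carbonyl should stop at the hemiketal, since the carbonyl has no α-hydrogen to enolise and the tetrahedral alkoxide next to the quaternary carbon persists at −78 °C.

Step 12
Reactants: 21 (3S,4S)-2-[4-(benzyloxy)-3-methoxyphenyl]-2-hydroxy lactol of 17
Product: 22 (2S,3S,4S)-2-[4-(benzyloxy)-3-methoxyphenyl]-4-[3-(benzyloxy)-4-methoxybenzyl]oxolane with the C3 spiro acetonide (dioxolane O and CH2 on C3)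
Conditions: Et3SiH, BF3·OEt2, CH2Cl2, −78 → −40 °C; aq. NaHCO3
Reagents that add atoms: none
Why: Ionic hydrogenation (Lewis-acid ionisation of the hemiketal to the aryl-stabilised cyclic oxocarbenium ion, then hydride transfer from the silane) should set C2 by inside attack on the envelope that holds the C4 benzyl pseudoequatorial and the C3 CH2 pseudoaxial, so hydride enters on the face of the C3 oxygen and the aryl group ends up cis to the benzyl group, while the low temperature spares the acetonide.

Step 13
Reactants: 22 (2S,3S,4S)-oxolane spiro acetonide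
Product: 23 (2S,3S,4S)-2-[4-(benzyloxy)-3-methoxyphenyl]-4-[3-(benzyloxy)-4-methoxybenzyl]-3-(hydroxymethyl)oxolan-3-ol
Conditions: AcOH/H2O (4:1), 40 °C
Reagents that add atoms: none
Why: Acid-catalysed acetal hydrolysis under weak acid should free the tertiary/primary diol without ionising the electron-rich benzylic C2–O bond.

Step 14
Reactants: 23 (2S,3S,4S)-oxolane diol
Product: 24 [(2S,3S,4S)-2-[4-(benzyloxy)-3-methoxyphenyl]-4-[3-(benzyloxy)-4-methoxybenzyl]-3-hydroxyoxolan-3-yl]methyl 4-methylbenzenesulfonate
Conditions: TsCl, Et3N, DMAP (cat.), CH2Cl2, 0 °C → rt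
Reagents that add atoms: p-toluenesulfonyl chloride, Cc1ccc(cc1)S(=O)(=O)Cl
Why: Sulfonylation should occur only at the primary hydroxyl because the tertiary alcohol is too hindered to react with TsCl.

Step 15
Reactants: 24 primary tosylate of the dibenzyl diol
Product: 26 target (2S,3S,4S)-2-(4-hydroxy-3-methoxyphenyl)-4-(3-hydroxy-4-methoxybenzyl)oxolane with the C3 spiro oxirane (O and CH2 on C3), via phenolic tosylate 25 (not isolated)
Conditions: H2 (1 atm), Pd/C, EtOAc/MeOH, rt; filtration; K2CO3, MeOH, 0 °C → rt
Reagents that add atoms: none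
Why: Hydrogenolysis of the two aryl benzyl ethers (much faster than cleavage of the ring benzylic C2–O bond, sulfonate inert) followed by 3-exo-tet intramolecular Williamson displacement of the tosylate by the C3 alkoxide should give the oxirane with C3 retained, in an order that never exposes the oxirane to H2 and Pd.

Compound list
1 | isovanillin (3-hydroxy-4-methoxybenzaldehyde) | COc1ccc(C=O)cc1O | starting material
2 | 3-(benzyloxy)-4-methoxybenzaldehyde | COc1ccc(C=O)cc1OCc1ccccc1 | intermediate
3 | [3-(benzyloxy)-4-methoxyphenyl]methanol | COc1ccc(CO)cc1OCc1ccccc1 | intermediate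
4 | 3-(benzyloxy)-4-methoxybenzyl bromide | COc1ccc(CBr)cc1OCc1ccccc1 | intermediate
5 | (R)-but-3-yn-2-ol | C[C@@H](O)C#C | starting material
6 | bis(bromomagnesium) derivative of 5 (C-alkynide and O-alkoxide) | C[C@@H](O[Mg]Br)C#C[Mg]Br | intermediate
7 | (R)-5-[3-(benzyloxy)-4-methoxyphenyl]pent-3-yn-2-ol | C[C@@H](O)C#CCc1ccc(OC)c(OCc2ccccc2)c1 | intermediate
8 | (2R,3E)-5-[3-(benzyloxy)-4-methoxyphenyl]pent-3-en-2-ol | C[C@@H](O)/C=C/Cc1ccc(OC)c(OCc2ccccc2)c1 | intermediate
9 | methyl (S)-2,2-dimethyl-1,3-dioxolane-4-carboxylate | COC(=O)[C@@H]1COC(C)(C)O1 | starting material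
10 | (S)-2,2-dimethyl-1,3-dioxolane-4-carboxylic acid | OC(=O)[C@@H]1COC(C)(C)O1 | intermediate
11 | (2R,3E)-5-[3-(benzyloxy)-4-methoxyphenyl]pent-3-en-2-yl (4S)-2,2-dimethyl-1,3-dioxolane-4-carboxylate | C[C@@H](OC(=O)[C@@H]1COC(C)(C)O1)/C=C/Cc1ccc(OC)c(OCc2ccccc2)c1 | intermediate
12 | trimethylsilyl ketene acetal of 11, Me3SiO cis to the dioxolane ring oxygen | C[C@@H](O/C(O[Si](C)(C)C)=C1\COC(C)(C)O1)/C=C/Cc2ccc(OC)c(OCc3ccccc3)c2 | intermediate
13 | trimethylsilyl ester of 14 | C/C=C/[C@H](Cc1ccc(OC)c(OCc2ccccc2)c1)[C@@]1(C(=O)O[Si](C)(C)C)COC(C)(C)O1 | intermediate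
14 | (4S)-4-{(2S,3E)-1-[3-(benzyloxy)-4-methoxyphenyl]pent-3-en-2-yl}-2,2-dimethyl-1,3-dioxolane-4-carboxylic acid | C/C=C/[C@H](Cc1ccc(OC)c(OCc2ccccc2)c1)[C@@]1(C(=O)O)COC(C)(C)O1 | intermediate
15 | secondary ozonide (1,2,4-trioxolane) of 14, trioxolane carbons undefined | CC1OC(OO1)[C@H](Cc2ccc(OC)c(OCc3ccccc3)c2)[C@@]4(C(=O)O)COC(C)(C)O4 | intermediate
16 | (4S)-4-{(2S)-1-[3-(benzyloxy)-4-methoxyphenyl]-3-hydroxypropan-2-yl}-2,2-dimethyl-1,3-dioxolane-4-carboxylic acid | OC[C@H](Cc1ccc(OC)c(OCc2ccccc2)c1)[C@@]1(C(=O)O)COC(C)(C)O1 | intermediate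
17 | (5S,9S)-9-[3-(benzyloxy)-4-methoxybenzyl]-2,2-dimethyl-1,3,7-trioxaspiro[4.4]nonan-6-one (spiro γ-lactone) | O=C1OC[C@H](Cc2ccc(OC)c(OCc3ccccc3)c2)[C@]12COC(C)(C)O2 | intermediate
18 | 4-bromo-2-methoxyphenol | COc1cc(Br)ccc1O | starting material
19 | 1-(benzyloxy)-4-bromo-2-methoxybenzene | COc1cc(Br)ccc1OCc1ccccc1 | intermediate
20 | [4-(benzyloxy)-3-methoxyphenyl]lithium | COc1cc([Li])ccc1OCc1ccccc1 | intermediate
21 | aryl lactol: 17 with C2 bearing OH and 4-(benzyloxy)-3-methoxyphenyl, (3S,4S), anomeric centre undefined | OC1(c2ccc(OCc3ccccc3)c(OC)c2)OC[C@H](Cc2ccc(OC)c(OCc3ccccc3)c2)[C@]12COC(C)(C)O2 | intermediate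
22 | (2S,3S,4S)-2-[4-(benzyloxy)-3-methoxyphenyl]-4-[3-(benzyloxy)-4-methoxybenzyl]oxolane, C3 spiro-fused to a 2,2-dimethyl-1,3-dioxolane | COc1ccc(C[C@H]2CO[C@@H](c3ccc(OCc4ccccc4)c(OC)c3)[C@@]23COC(C)(C)O3)cc1OCc1ccccc1 | intermediate
23 | (2S,3S,4S)-2-[4-(benzyloxy)-3-methoxyphenyl]-4-[3-(benzyloxy)-4-methoxybenzyl]-3-(hydroxymethyl)oxolan-3-ol | COc1ccc(C[C@H]2CO[C@@H](c3ccc(OCc4ccccc4)c(OC)c3)[C@@]2(O)CO)cc1OCc1ccccc1 | intermediate
24 | primary 4-methylbenzenesulfonate of 23 | COc1ccc(C[C@H]2CO[C@@H](c3ccc(OCc4ccccc4)c(OC)c3)[C@@]2(O)COS(=O)(=O)c5ccc(C)cc5)cc1OCc6ccccc6 | intermediate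
25 | debenzylated (bis-phenolic) hydroxy tosylate | COc1ccc(C[C@H]2CO[C@@H](c3ccc(O)c(OC)c3)[C@@]2(O)COS(=O)(=O)c4ccc(C)cc4)cc1O | intermediate
26 | CNP0184956.1, (2S,3S,4S) in oxolane numbering, C3 spiro-fused to the oxirane | COc1ccc(C[C@H]2CO[C@@H](c3ccc(O)c(OC)c3)[C@@]23CO3)cc1O | target

Total step count: 15
Longest linear sequence: 13 steps (steps 1–5, 7–9 and 11–15, from isovanillin)

Steps most likely to fail

Step 8. The risk is enolisation without lithium chelation to the ring oxygen (or partial β-elimination of that oxygen before silylation), which would give the ketene acetal with Me3SiO trans to the ring oxygen and so create C3 with the wrong configuration relative to C4. The fallback sets out from bromide 4 and comes back at acid 14; it applies if the opposite geometry forms cleanly. Bought (S)-but-3-yn-2-ol is converted with EtMgBr into the bis(bromomagnesium) derivative of (S)-but-3-yn-2-ol F1 and coupled with 4 under CuCl catalysis as in step 4 to give (S)-5-[3-(benzyloxy)-4-methoxyphenyl]pent-3-yn-2-ol F2. Lindlar semihydrogenation (H2, Pd/CaCO3 poisoned with Pb(OAc)2, quinoline) gives (2S,3Z)-5-[3-(benzyloxy)-4-methoxyphenyl]pent-3-en-2-ol F3, and esterification with 10 as in step 7 gives the (2S,3Z)-pentenyl dioxolanecarboxylate F4. Enolisation and silylation as in step 8 would then give the ketene acetal of opposite geometry F5, which should rearrange through the mirror-image chair (carbinol methyl equatorial, benzylic arm axial, ring oxygen axial) to the same silyl ester 13 and, after work-up, to 14.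

Step 12. The risk is poor facial selectivity in hydride transfer to the oxocarbenium ion, or loss of the acetonide under the Lewis acid. The fallback sets out from lactol 21 and comes back at 22. The open hydroxy ketone tautomer of 21 is reduced with Zn(BH4)2 in Et2O at −20 °C. Chelation of zinc between the ketone oxygen and the dioxolane oxygen should direct hydride to the face opposite the C4 branch and give the (S)-benzylic 1,4-diol F6, which has the C2 configuration of the target. Selective tosylation of the primary hydroxyl (TsCl, Et3N, DMAP) gives the primary tosylate of the 1,4-diol F7, and KOtBu in THF closes the oxolane by 5-exo-tet Williamson displacement with retention at C2 to give 22.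

Step 15. The risk is over-reduction during debenzylation, that is, hydrogenolytic opening of the ring benzylic C2–O bond of the electron-rich 2-aryl oxolane. The fallback changes the protecting-group plan so that no hydrogenolysis is run once that bond exists; it sets out from lactone 17 and bromophenol 18 and comes back at 25.
- Hydrogenolysis of 17 (H2, Pd/C, EtOAc) gives the phenolic spiro lactone F8, which is silylated (TBSCl, imidazole, DMF) to the silyl ether spiro lactone F9.
- Bromophenol 18 is silylated in the same way to (4-bromo-2-methoxyphenoxy)(tert-butyl)dimethylsilane F10. Bromine–lithium exchange (n-BuLi, THF, −78 °C) gives the silyloxy aryllithium F11, which adds to F9 as in step 11 to give the bis-silylated lactol F12.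
- Reduction as in step 12 gives the bis-silylated oxolane acetonide F13, hydrolysis as in step 13 gives the bis-silylated diol F14, and tosylation as in step 14 gives the bis-silylated primary tosylate F15.
- Bu4NF buffered with AcOH in THF at 0 °C removes both aryl silyl ethers to give 25, which is closed with K2CO3 in MeOH as in the second half of step 15.

Further compounds
F1 | step 8 | bis(bromomagnesium) derivative of (S)-but-3-yn-2-ol | C[C@H](O[Mg]Br)C#C[Mg]Br
F2 | step 8 | (S)-5-[3-(benzyloxy)-4-methoxyphenyl]pent-3-yn-2-ol | C[C@H](O)C#CCc1ccc(OC)c(OCc2ccccc2)c1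
F3 | step 8 | (2S,3Z)-5-[3-(benzyloxy)-4-methoxyphenyl]pent-3-en-2-ol | C[C@H](O)/C=C\Cc1ccc(OC)c(OCc2ccccc2)c1
F4 | step 8 | (2S,3Z)-5-[3-(benzyloxy)-4-methoxyphenyl]pent-3-en-2-yl (4S)-2,2-dimethyl-1,3-dioxolane-4-carboxylate | C[C@H](OC(=O)[C@@H]1COC(C)(C)O1)/C=C\Cc2ccc(OC)c(OCc3ccccc3)c2
F5 | step 8 | trimethylsilyl ketene acetal of F4, Me3SiO trans to the dioxolane ring oxygen | C[C@H](O/C(O[Si](C)(C)C)=C1/COC(C)(C)O1)/C=C\Cc2ccc(OC)c(OCc3ccccc3)c2
F6 | step 12 | (S)-benzylic 1,4-diol from chelation-controlled reduction of the open form of 21 | O[C@@H](c1ccc(OCc2ccccc2)c(OC)c1)[C@@]1(COC(C)(C)O1)[C@H](CO)Cc1ccc(OC)c(OCc2ccccc2)c1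
F7 | step 12 | primary 4-methylbenzenesulfonate of F6 | O[C@@H](c1ccc(OCc2ccccc2)c(OC)c1)[C@@]1(COC(C)(C)O1)[C@H](COS(=O)(=O)c1ccc(C)cc1)Cc1ccc(OC)c(OCc2ccccc2)c1
F8 | step 15 | phenolic spiro lactone (17 without its benzyl group) | O=C1OC[C@H](Cc2ccc(OC)c(O)c2)[C@]12COC(C)(C)O2
F9 | step 15 | tert-butyldimethylsilyl ether of F8 | O=C1OC[C@H](Cc2ccc(OC)c(O[Si](C)(C)C(C)(C)C)c2)[C@]12COC(C)(C)O2
F10 | step 15 | (4-bromo-2-methoxyphenoxy)(tert-butyl)dimethylsilane | COc1cc(Br)ccc1O[Si](C)(C)C(C)(C)C
F11 | step 15 | [4-(tert-butyldimethylsilyloxy)-3-methoxyphenyl]lithium | COc1cc([Li])ccc1O[Si](C)(C)C(C)(C)C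
F12 | step 15 | bis-silylated aryl lactol (anomeric centre undefined) | OC1(c2ccc(O[Si](C)(C)C(C)(C)C)c(OC)c2)OC[C@H](Cc2ccc(OC)c(O[Si](C)(C)C(C)(C)C)c2)[C@]12COC(C)(C)O2
F13 | step 15 | bis-silylated (2S,3S,4S)-oxolane spiro acetonide | COc1ccc(C[C@H]2CO[C@@H](c3ccc(O[Si](C)(C)C(C)(C)C)c(OC)c3)[C@@]23COC(C)(C)O3)cc1O[Si](C)(C)C(C)(C)C
F14 | step 15 | bis-silylated (2S,3S,4S)-oxolane diol | COc1ccc(C[C@H]2CO[C@@H](c3ccc(O[Si](C)(C)C(C)(C)C)c(OC)c3)[C@@]2(O)CO)cc1O[Si](C)(C)C(C)(C)C
F15 | step 15 | primary 4-methylbenzenesulfonate of F14 | COc1ccc(C[C@H]2CO[C@@H](c3ccc(O[Si](C)(C)C(C)(C)C)c(OC)c3)[C@@]2(O)COS(=O)(=O)c4ccc(C)cc4)cc1O[Si](C)(C)C(C)(C)C
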